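Assumption (remark on the chemistry): the target has no stereocentre and the diaryl ether axis is taken as freely rotating, so no stereocontrol is planned; alcohol 3 is used as the racemate.

## The problem

Compound 18 consists of two coumarins joined by one oxygen. C8 of a 7-methoxycoumarin (coumarin A, unprimed atoms) is bonded through an ether oxygen to C8' of 5,7-dihydroxycoumarin (coumarin B, primed atoms; its benzene ring is called ring B). With no stereocentre and no configurationally stable axis, the difficulty is entirely regiochemistry and chemoselectivity. The ether is the hard bond: C8 lies between C8a–O1 and the C7 methoxy group, and C8' between C8a'–O1' and the C7' hydroxyl, so it is tetra-ortho-substituted and joins two electron-rich rings, neither of which is an electrophile in its final form. Ring B is a 1,2,3,5-tetraoxygenated benzene whose three phloroglucinol oxygens play different parts (lactone O1', free 5'-OH and 7'-OH); the oxygen next to the ether carbon must be singled out as O1', and C4' must be attached ortho to it. The lactones open with hydroxide or alkoxide and their C3=C4 bonds can be hydrogenated; ring B and all its protected precursors are easily oxidised and C-alkylated; the aryl methyl ether must survive the last deprotection. The enabling feature lies in coumarin A: without O1, the atoms C2, C3, C4, C4a and C8a form the five-membered ring of an indan-1-one whose carbonyl carbon is bonded to the aryl carbon next to C8. A ketone there can first activate a leaving group on the future C8 for ether formation and then accept oxygen between itself and the future C8a.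

## Retrosynthesis

**18 from 17.** The two O–benzyl bonds of 5',7'-di-O-benzyl ether 17 are cut last. Benzyl ethers are chosen because they survive carbonate at 90 °C, peracid, DDQ, dilute acid and 215 °C. They are to be removed with BCl3 and a cation scavenger, not by hydrogenolysis, which would endanger both C3=C4 bonds.

**17 from 13 through 15 and 14.** Pyranone B is cut at C3'–C4' and O1'–C2' (olefination–lactonisation of salicylaldehyde 15, via cinnamate 16), then at C4a'–C4' (ortho-formylation of phenol 14), then at the methoxymethyl ether of 13. A direct annulation on an unprotected triol would give 6-aryloxy and 8-aryloxy coumarins, since two hydroxyls flank each free ring carbon. With one oxygen masked differently, phenol 14 has a single free ortho carbon, and that carbon is C4a'.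

**13 from 12.** The C3=C4 double bond of coumarin A is taken back to the 3,4-dihydrocoumarin 12. The forward step is a dehydrogenation assisted by the C7 methoxy group, and it must leave ring B and the benzyl ethers alone.

**12 from 11 (key disconnection).** O1–C8a is cut, with the carbonyl carbon returned to C8a: the Baeyer–Villiger retron. The neighbouring cuts, C4–C4a or C3–C4, would require a free phenol at C8a beside the hindered ether and a separate activating group for making that ether. Indanone 11 already holds all three pyranone carbons, and its ketone is the activating group. The forward reaction must migrate the aryl carbon, not the methylene, and must not oxidise ring B.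

**11 from 5 and 10.** The aryl–oxygen bond at C7 of the indanone is cut to give fluoro ketone 5 and phenol 10, two fragments of similar size. The fluoride is ortho to a carbonyl that the five-membered ring holds coplanar with the arene; the forward step is an addition–elimination with a di-ortho-substituted phenoxide.

**5 from 1 and 2 through 4 and 3.** C3–C3a is cut (Nazarov-type closure of aryl vinyl ketone 4), then the carbinol oxidation level (alcohol 3), then the bond from the carbonyl carbon to the vinyl group (aldehyde 1 and vinylmagnesium bromide 2). A Friedel–Crafts closure of an arylpropanoic acid would attack the wrong ortho carbon, so the acyl carbon must already be on the ring next to fluorine. In 4 the only free ortho carbon is para to the methoxy group.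

**10 from 6 through 9, 8 and 7.** The phenolic oxygen of 10 comes from the formyl carbon of aldehyde 8 by aryl migration (formate 9). Before it is removed, that formyl group differentiates the three hydroxyls of 2,4,6-trihydroxybenzaldehyde 6: two are benzylated (7), and the hydrogen-bonded third then receives the methoxymethyl group (8).

## Roads not taken

**Alternative 1:** Both pyranones are cut at C4–C4a and C4'–C4a'. The precursor is the bis(propiolate) A2, 2-[2,4-bis(benzyloxy)-6-(propioloyloxy)phenoxy]-3-methoxyphenyl propiolate. Ph3PAuCl with AgSbF6 would activate both alkynes, and each arene would attack its own alkyne to give the dibenzyl bicoumarin A1, which is the same compound as 17.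
- Merits: two rings and two C–C bonds form in one step, the route is convergent, and it needs no dehydrogenation and no formylation–olefination. It would be about four steps shorter than the chosen route, so in step economy it is the better plan.
- Weak points: the two arenes differ greatly in nucleophilicity. Ring B carries three donors, while the attacking carbon of ring A is para to one methoxy group on a ring deactivated by its own acyloxy group. The slow half is exposed to alkyne hydration, ester cleavage and ipso attack at the ether-bearing carbon. A2 is a pair of activated esters of hindered phenols, and it still needs the same tetra-ortho-substituted ether beforehand.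
- What the chosen plan sets against it: every pyranone C–C bond is made by carbonyl chemistry whose position is fixed by the substrate, the two lactones are built one after the other under conditions suited to each, and no step relies on a weakly nucleophilic arene.

**Alternative 2:** Ring B is built from an open chain by cutting C4a'–C5'. Base would form the extended enolate of the dioxinone keto ester A4, methyl 4-[2-(dimethoxymethyl)-6-methoxyphenoxy]-4-(2,2-dimethyl-4-oxo-4H-1,3-dioxin-6-yl)-3-oxobutanoate. Its ring carbon would attack the methyl ester, and aromatisation would give the benzodioxinone A3, 8-[2-(dimethoxymethyl)-6-methoxyphenoxy]-5,7-dihydroxy-2,2-dimethyl-4H-1,3-benzodioxin-4-one.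
- Merits: the oxygen pattern of ring B and the carbon on C4a' arrive in defined positions, with O1' and that carbon tied together in the acetonide. No selective protection or directed formylation is needed, and in that one respect it is better than the chosen plan.
- Weak points: it constructs a benzene ring that can be bought with all three oxygens in place. A4 carries an aryloxy group on a carbon between a ketone and the dioxinone, where it is acidic and can be lost by elimination, and it is hard to assemble. After A3, the carboxyl carbon must still be reduced and extended by two carbons, the diol protected, and ring A (present only as an acetal-masked aldehyde) given its ring oxygen and all three pyranone carbons. Neither lactone is made in the key step, and the route would be the longest of the four.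
- What the chosen plan sets against it: the differentiation of the ring B oxygens is obtained in one step, from the hydrogen bond in 6.

**Alternative 3:** O1'–C8a' is cut as a C–H oxidation. Riboflavin, blue light and oxygen would isomerise the E-cinnamic acid A6, (2E)-3-{2,4-bis(methoxymethoxy)-5-[(7-methoxy-2-oxo-2H-chromen-8-yl)oxy]phenyl}prop-2-enoic acid, to the Z acid and oxidise the arene so that the carboxylate bonds to C8a'. The product would be the 5',7'-bis(methoxymethyl) ether A5 of the target.
- Merits: ring B needs only two protected oxygens, so no three-way differentiation arises. The ring closure is late, mild and metal-free, and the final acetal cleavage is gentler than a debenzylation. These are real advantages over the chosen plan.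
- Weak points: the carbon to be oxidised is meta to both methoxymethoxy donors and ortho only to the aryloxy group, so the arene radical cation has little positive charge there. Attack at a donor-bearing carbon, followed by rearrangement or loss of a group, is a plausible competing path. The tetraoxygenated ring under light and oxygen invites quinone formation, and the coumarin A chromophore can absorb or quench. A6 still requires the hindered ether and a finished coumarin A.
- What the chosen plan sets against it: the oxygen on C8a' is present from the start as one of the phloroglucinol oxygens, so the regiochemistry of ring closure is never in question. The price is three protecting-group steps and a BCl3 deprotection.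

Key step: step 8

## Route

Step 1
Reactants: 1 2-fluoro-3-methoxybenzaldehyde; 2 vinylmagnesium bromide
Product: 3 (±)-1-(2-fluoro-3-methoxyphenyl)prop-2-en-1-ol
Conditions: THF, −78 to 0 °C; aq. NH4Cl
Reagents that add atoms: none
Why: 1,2-Addition of a vinyl Grignard reagent to a non-enolisable aryl aldehyde; the carbinol centre forms as a racemate and is removed in step 2.

Step 2
Reactants: 3 (±)-1-(2-fluoro-3-methoxyphenyl)prop-2-en-1-ol
Product: 4 1-(2-fluoro-3-methoxyphenyl)prop-2-en-1-one
Conditions: activated MnO2, CH2Cl2, rt; used crude at once
Reagents that add atoms: none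
Why: Oxidation of an allylic and benzylic secondary alcohol with MnO2; the aryl vinyl ketone polymerises easily and is therefore not stored.

Step 3
Reactants: 4 1-(2-fluoro-3-methoxyphenyl)prop-2-en-1-one
Product: 5 7-fluoro-6-methoxy-2,3-dihydro-1H-inden-1-one
Conditions: CF3SO3H, ClCH2CH2Cl, 0 to 50 °C
Reagents that add atoms: none
Why: Nazarov-type cyclisation of an aryl vinyl ketone in superacid: the protonated enone closes onto the only free ortho carbon, which is para to the methoxy group, and rearomatisation gives the indanone; known for aryl vinyl ketones and their 3-chloropropiophenone precursors.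

Step 4
Reactants: 6 2,4,6-trihydroxybenzaldehyde
Product: 7 2,4-bis(benzyloxy)-6-hydroxybenzaldehyde
Conditions: BnBr (2.1 equiv), K2CO3, DMF, 0 °C to rt
Reagents that add atoms: benzyl bromide, BrCc1ccccc1
Why: Williamson ether synthesis: the 4-hydroxyl and one ortho hydroxyl are alkylated, while the last ortho hydroxyl is held in a hydrogen bond to the formyl oxygen and resists alkylation under carbonate conditions.

Step 5
Reactants: 7 2,4-bis(benzyloxy)-6-hydroxybenzaldehyde
Product: 8 2,4-bis(benzyloxy)-6-(methoxymethoxy)benzaldehyde
Conditions: NaH, MOMCl, DMF, 0 °C to rt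
Reagents that add atoms: chloromethyl methyl ether, COCCl
Why: O-Alkylation of the sodium phenoxide; full deprotonation with NaH overcomes the hydrogen bond that protected this hydroxyl in step 4.

Step 6
Reactants: 8 2,4-bis(benzyloxy)-6-(methoxymethoxy)benzaldehyde
Product: 10 2,4-bis(benzyloxy)-6-(methoxymethoxy)phenol, via aryl formate 9 (not isolated)
Conditions: mCPBA, CH2Cl2, 0 °C to rt; then K2CO3 (cat.), MeOH, 0 °C; under argon
Reagents that add atoms: m-chloroperbenzoic acid, OOC(=O)c1cccc(Cl)c1
Why: Dakin-type Baeyer–Villiger oxidation of an aryl aldehyde: aryl migration is fast because the migrating carbon has two ortho and one para oxygen donor, and the formate is cleaved by base-catalysed methanolysis.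

Step 7
Reactants: 5 7-fluoro-6-methoxy-2,3-dihydro-1H-inden-1-one; 10 2,4-bis(benzyloxy)-6-(methoxymethoxy)phenol
Product: 11 7-[2,4-bis(benzyloxy)-6-(methoxymethoxy)phenoxy]-6-methoxy-2,3-dihydro-1H-inden-1-one
Conditions: Cs2CO3, DMSO, 90 °C, argon
Reagents that add atoms: none
Why: Nucleophilic aromatic substitution by addition–elimination: fluoride ortho to the coplanar ring ketone is displaced by the caesium phenoxide through a Meisenheimer adduct whose charge is delocalised into the carbonyl; known for 7-fluoroindan-1-ones and 2-fluoroaryl ketones with phenoxides.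

Step 8
Reactants: 11 7-[2,4-bis(benzyloxy)-6-(methoxymethoxy)phenoxy]-6-methoxy-2,3-dihydro-1H-inden-1-one
Product: 12 8-[2,4-bis(benzyloxy)-6-(methoxymethoxy)phenoxy]-7-methoxy-3,4-dihydro-2H-chromen-2-one
Conditions: mCPBA (1.3 equiv), solid NaHCO3, CH2Cl2, 0 °C to rt, dark; Na2S2O3 quench
Reagents that add atoms: m-chloroperbenzoic acid, OOC(=O)c1cccc(Cl)c1
Why: Baeyer–Villiger oxidation: the peracid adds to the C1 carbonyl of 11 to give the tetrahedral Criegee adduct, and aryl carbon C7a shifts from C1 to the proximal peroxide oxygen, antiperiplanar to the breaking O–O bond, as 3-chlorobenzoate leaves. The closest known reaction type is the peracid oxidation of 1-indanones to 3,4-dihydrocoumarins by aryl migration. The six-membered lactone is not closed by a cyclisation; it arises by 1,2-shift ring expansion of the five-membered ketone, so O1–C8a forms while all ring atoms stay connected. No stereocentre is formed. Aryl migration in preference to migration of the C2 methylene is required, and it is secured because the migrating sp2 carbon carries the aryloxy donor in the ortho position, which stabilises the electron-deficient transition state. Chemoselectivity against electrophilic hydroxylation of ring B is also required; it rests on NaHCO3 removing the carboxylic acid that catalyses arene oxidation, on a small excess of peracid and on low temperature. The benzyl and methoxymethyl ethers are inert to buffered peracid, and the aryl lactone is kept away from aqueous base in the work-up.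

Step 9
Reactants: 12 8-[2,4-bis(benzyloxy)-6-(methoxymethoxy)phenoxy]-7-methoxy-3,4-dihydro-2H-chromen-2-one
Product: 13 8-[2,4-bis(benzyloxy)-6-(methoxymethoxy)phenoxy]-7-methoxy-2H-chromen-2-one
Conditions: DDQ, 1,4-dioxane, reflux
Reagents that add atoms: none
Why: DDQ dehydrogenation, known for 3,4-dihydrocoumarins: hydride is abstracted from benzylic C4, where the cation is stabilised through C4a by the para-related C7 methoxy group, and loss of H3 gives the conjugated coumarin.

Step 10
Reactants: 13 8-[2,4-bis(benzyloxy)-6-(methoxymethoxy)phenoxy]-7-methoxy-2H-chromen-2-one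
Product: 14 8-[2,4-bis(benzyloxy)-6-hydroxyphenoxy]-7-methoxy-2H-chromen-2-one
Conditions: HCl, MeOH/THF, 50 °C
Reagents that add atoms: none
Why: Acid-catalysed acetal cleavage of the methoxymethyl ether; the benzyl ethers, the methyl ether and the coumarin lactone are stable to dilute HCl in methanol.

Step 11
Reactants: 14 8-[2,4-bis(benzyloxy)-6-hydroxyphenoxy]-7-methoxy-2H-chromen-2-one
Product: 15 4,6-bis(benzyloxy)-2-hydroxy-3-[(7-methoxy-2-oxo-2H-chromen-8-yl)oxy]benzaldehyde
Conditions: MgCl2, Et3N, (CH2O)n, MeCN, reflux; aq. HCl work-up
Reagents that add atoms: paraformaldehyde (as formaldehyde), C=O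
Why: Magnesium-mediated ortho-formylation (Casnati–Skattebøl): formaldehyde is delivered within the magnesium phenoxide to the only free ortho carbon, which becomes C4a'; the other free ring carbon is para to the hydroxyl and is not reached.

Step 12
Reactants: 15 4,6-bis(benzyloxy)-2-hydroxy-3-[(7-methoxy-2-oxo-2H-chromen-8-yl)oxy]benzaldehyde
Product: 17 5,7-bis(benzyloxy)-8-[(7-methoxy-2-oxo-2H-chromen-8-yl)oxy]-2H-chromen-2-one, via E-cinnamate ester 16 (not isolated)
Conditions: Ph3P=CHCO2Et, N,N-diethylaniline, reflux
Reagents that add atoms: ethyl (triphenylphosphoranylidene)acetate, CCOC(=O)C=P(c1ccccc1)(c1ccccc1)c1ccccc1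
Why: Wittig olefination of the salicylaldehyde with a stabilised ylide, then thermal E to Z isomerisation and lactonisation of the 2-hydroxycinnamate in boiling N,N-diethylaniline, the standard one-flask coumarin synthesis.

Step 13
Reactants: 17 5,7-bis(benzyloxy)-8-[(7-methoxy-2-oxo-2H-chromen-8-yl)oxy]-2H-chromen-2-one
Product: 18 8-[(5,7-dihydroxy-2-oxo-2H-chromen-8-yl)oxy]-7-methoxy-2H-chromen-2-one
Conditions: BCl3, C6HMe5, CH2Cl2, −78 °C; then MeOH, H2O
Reagents that add atoms: none
Why: Lewis acid debenzylation with BCl3 and pentamethylbenzene as a non-basic benzyl cation scavenger, which prevents C-benzylation of the phloroglucinol-type ring; the lactone double bonds and the methyl ether are not touched at low temperature.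

## Compound list

1 | 2-fluoro-3-methoxybenzaldehyde | COc1cccc(C=O)c1F | starting material
2 | vinylmagnesium bromide | C=C[Mg]Br | starting material
3 | (±)-1-(2-fluoro-3-methoxyphenyl)prop-2-en-1-ol (racemate) | COc1cccc(C(O)C=C)c1F | intermediate
4 | 1-(2-fluoro-3-methoxyphenyl)prop-2-en-1-one | COc1cccc(C(=O)C=C)c1F | intermediate
5 | 7-fluoro-6-methoxy-2,3-dihydro-1H-inden-1-one | COc1ccc2CCC(=O)c2c1F | intermediate
6 | 2,4,6-trihydroxybenzaldehyde | O=Cc1c(O)cc(O)cc1O | starting material
7 | 2,4-bis(benzyloxy)-6-hydroxybenzaldehyde | O=Cc1c(O)cc(OCc2ccccc2)cc1OCc1ccccc1 | intermediate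
8 | 2,4-bis(benzyloxy)-6-(methoxymethoxy)benzaldehyde | COCOc1cc(OCc2ccccc2)cc(OCc2ccccc2)c1C=O | intermediate
9 | 2,4-bis(benzyloxy)-6-(methoxymethoxy)phenyl formate (not isolated) | O=COc1c(OCOC)cc(OCc2ccccc2)cc1OCc1ccccc1 | intermediate
10 | 2,4-bis(benzyloxy)-6-(methoxymethoxy)phenol | Oc1c(OCOC)cc(OCc2ccccc2)cc1OCc1ccccc1 | intermediate
11 | 7-[2,4-bis(benzyloxy)-6-(methoxymethoxy)phenoxy]-6-methoxy-2,3-dihydro-1H-inden-1-one | COc1ccc2CCC(=O)c2c1Oc1c(OCc3ccccc3)cc(OCc3ccccc3)cc1OCOC | intermediate
12 | 8-[2,4-bis(benzyloxy)-6-(methoxymethoxy)phenoxy]-7-methoxy-3,4-dihydro-2H-chromen-2-one | COc1ccc2CCC(=O)Oc2c1Oc1c(OCc3ccccc3)cc(OCc3ccccc3)cc1OCOC | intermediate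
13 | 8-[2,4-bis(benzyloxy)-6-(methoxymethoxy)phenoxy]-7-methoxy-2H-chromen-2-one | COc1ccc2ccc(=O)oc2c1Oc1c(OCc3ccccc3)cc(OCc3ccccc3)cc1OCOC | intermediate
14 | 8-[2,4-bis(benzyloxy)-6-hydroxyphenoxy]-7-methoxy-2H-chromen-2-one | COc1ccc2ccc(=O)oc2c1Oc1c(OCc3ccccc3)cc(OCc3ccccc3)cc1O | intermediate
15 | 4,6-bis(benzyloxy)-2-hydroxy-3-[(7-methoxy-2-oxo-2H-chromen-8-yl)oxy]benzaldehyde | COc1ccc2ccc(=O)oc2c1Oc1c(OCc3ccccc3)cc(OCc3ccccc3)c(C=O)c1O | intermediate
16 | ethyl (2E)-3-{4,6-bis(benzyloxy)-2-hydroxy-3-[(7-methoxy-2-oxo-2H-chromen-8-yl)oxy]phenyl}prop-2-enoate (not isolated) | COc1ccc2ccc(=O)oc2c1Oc1c(OCc3ccccc3)cc(OCc3ccccc3)c(/C=C/C(=O)OCC)c1O | intermediate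
17 | 5,7-bis(benzyloxy)-8-[(7-methoxy-2-oxo-2H-chromen-8-yl)oxy]-2H-chromen-2-one | COc1ccc2ccc(=O)oc2c1Oc1c(OCc3ccccc3)cc(OCc3ccccc3)c3ccc(=O)oc13 | intermediate
18 | 8-[(5,7-dihydroxy-2-oxo-2H-chromen-8-yl)oxy]-7-methoxy-2H-chromen-2-one | COc1ccc2ccc(=O)oc2c1Oc1c(O)cc(O)c2ccc(=O)oc12 | target

## Step count and least certain steps

Total: 13 steps. Longest linear sequence: 10 steps (steps 4–13 from 6; the branch from 1, steps 1–3 and 7–13, is equally long).

**Step 8 (key step).** Oxygen insertion at the hindered, donor-conjugated ketone may be slow. The peracid could then hydroxylate the unprotected, very electron-rich ring B, or to a lesser extent the methylene group could migrate. The fallback gives up the ring expansion and builds pyranone A by the sequence used for pyranone B. It sets out from 1 and 10.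
- Displacement of the aldehyde-activated fluoride of 1 by 10 (K2CO3, DMF, 100 °C) would give 2-[2,4-bis(benzyloxy)-6-(methoxymethoxy)phenoxy]-3-methoxybenzaldehyde F1.
- Dakin oxidation with mCPBA at 0 °C, where an aryl aldehyde reacts far faster than an aryl ketone, would give 2-[2,4-bis(benzyloxy)-6-(methoxymethoxy)phenoxy]-3-methoxyphenyl formate F2, and methanolysis would give 2-[2,4-bis(benzyloxy)-6-(methoxymethoxy)phenoxy]-3-methoxyphenol F3.
- Magnesium-mediated ortho-formylation at the only free ortho carbon would give 3-[2,4-bis(benzyloxy)-6-(methoxymethoxy)phenoxy]-2-hydroxy-4-methoxybenzaldehyde F4.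
- Ph3P=CHCO2Et in boiling N,N-diethylaniline would pass through ethyl (2E)-3-{3-[2,4-bis(benzyloxy)-6-(methoxymethoxy)phenoxy]-2-hydroxy-4-methoxyphenyl}prop-2-enoate F5 and lactonise, returning to the route at 13.

**Step 7.** Deprotonation of the indanone at C2 and aldol self-condensation may outrun the slow displacement, since the phenoxide is di-ortho-substituted and the fluoride is flanked by a methoxy group. The fallback forms the ether on a non-enolisable aldehyde and closes the five-membered ketone afterwards under neutral conditions. It sets out from 10 and purchased 6-bromo-2-fluoro-3-methoxybenzaldehyde F6.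
- K2CO3 in DMF at 90 °C would give 2-[2,4-bis(benzyloxy)-6-(methoxymethoxy)phenoxy]-6-bromo-3-methoxybenzaldehyde F7.
- Suzuki–Miyaura coupling with K[CH2=CHBF3] (PdCl2(dppf), Cs2CO3, THF/H2O) would give 2-[2,4-bis(benzyloxy)-6-(methoxymethoxy)phenoxy]-6-ethenyl-3-methoxybenzaldehyde F8.
- Rhodium-catalysed intramolecular hydroacylation ([Rh(nbd)(dppe)]ClO4 activated with H2, CH2Cl2, rt), known for 2-vinylbenzaldehydes, would return to the route at 11.

**Step 3.** The aryl vinyl ketone may polymerise before it cyclises, because the fluorine-bearing ring is only a moderate nucleophile, and strong acid may cleave the methyl ether. The fallback replaces 1 and 2 by purchased F6. Suzuki–Miyaura vinylation as above would give 6-ethenyl-2-fluoro-3-methoxybenzaldehyde F9, and the same rhodium-catalysed hydroacylation would return to the route at 5.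

**Step 9.** Dehydrogenation may stall at reflux, while DDQ slowly oxidises ring B or the benzylic ether C–H bonds. The fallback introduces the double bond by selenoxide elimination and sets out from 12.
- LiN(SiMe3)2 and PhSeCl in THF at −78 °C would give racemic 8-[2,4-bis(benzyloxy)-6-(methoxymethoxy)phenoxy]-7-methoxy-3-(phenylselanyl)-3,4-dihydro-2H-chromen-2-one F10.
- H2O2 in CH2Cl2 at 0 °C would give the selenoxide, 8-[2,4-bis(benzyloxy)-6-(methoxymethoxy)phenoxy]-7-methoxy-3-(phenylseleninyl)-3,4-dihydro-2H-chromen-2-one F11, which would undergo syn elimination towards C4 and return to the route at 13.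

**Step 4.** Alkylation may run on to the tribenzyl ether, or C-benzylation of the phloroglucinol nucleus may compete, eroding the selectivity. The fallback sets out from 6. Exhaustive benzylation (excess BnBr, K2CO3, DMF, 60 °C) would give 2,4,6-tris(benzyloxy)benzaldehyde F12, and MgBr2·OEt2 would remove one ortho benzyl group by chelation between the formyl and ether oxygens, returning to the route at 7.

## Further compounds

F1 | step 8 | 2-[2,4-bis(benzyloxy)-6-(methoxymethoxy)phenoxy]-3-methoxybenzaldehyde | COc1cccc(C=O)c1Oc1c(OCc2ccccc2)cc(OCc2ccccc2)cc1OCOC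
F2 | step 8 | 2-[2,4-bis(benzyloxy)-6-(methoxymethoxy)phenoxy]-3-methoxyphenyl formate | COc1cccc(OC=O)c1Oc1c(OCc2ccccc2)cc(OCc2ccccc2)cc1OCOC
F3 | step 8 | 2-[2,4-bis(benzyloxy)-6-(methoxymethoxy)phenoxy]-3-methoxyphenol | COc1cccc(O)c1Oc1c(OCc2ccccc2)cc(OCc2ccccc2)cc1OCOC
F4 | step 8 | 3-[2,4-bis(benzyloxy)-6-(methoxymethoxy)phenoxy]-2-hydroxy-4-methoxybenzaldehyde | COc1ccc(C=O)c(O)c1Oc1c(OCc2ccccc2)cc(OCc2ccccc2)cc1OCOC
F5 | step 8 | ethyl (2E)-3-{3-[2,4-bis(benzyloxy)-6-(methoxymethoxy)phenoxy]-2-hydroxy-4-methoxyphenyl}prop-2-enoate | CCOC(=O)/C=C/c1ccc(OC)c(Oc2c(OCc3ccccc3)cc(OCc3ccccc3)cc2OCOC)c1O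
F6 | step 7 | 6-bromo-2-fluoro-3-methoxybenzaldehyde (purchased) | COc1ccc(Br)c(C=O)c1F
F7 | step 7 | 2-[2,4-bis(benzyloxy)-6-(methoxymethoxy)phenoxy]-6-bromo-3-methoxybenzaldehyde | COc1ccc(Br)c(C=O)c1Oc1c(OCc2ccccc2)cc(OCc2ccccc2)cc1OCOC
F8 | step 7 | 2-[2,4-bis(benzyloxy)-6-(methoxymethoxy)phenoxy]-6-ethenyl-3-methoxybenzaldehyde | COc1ccc(C=C)c(C=O)c1Oc1c(OCc2ccccc2)cc(OCc2ccccc2)cc1OCOC
F9 | step 3 | 6-ethenyl-2-fluoro-3-methoxybenzaldehyde | COc1ccc(C=C)c(C=O)c1F
F10 | step 9 | 8-[2,4-bis(benzyloxy)-6-(methoxymethoxy)phenoxy]-7-methoxy-3-(phenylselanyl)-3,4-dihydro-2H-chromen-2-one (racemate) | COc1ccc2CC([Se]c3ccccc3)C(=O)Oc2c1Oc1c(OCc3ccccc3)cc(OCc3ccccc3)cc1OCOC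
F11 | step 9 | 8-[2,4-bis(benzyloxy)-6-(methoxymethoxy)phenoxy]-7-methoxy-3-(phenylseleninyl)-3,4-dihydro-2H-chromen-2-one (mixture of stereoisomers) | COc1ccc2CC([Se](=O)c3ccccc3)C(=O)Oc2c1Oc1c(OCc3ccccc3)cc(OCc3ccccc3)cc1OCOC
F12 | step 4 | 2,4,6-tris(benzyloxy)benzaldehyde | O=Cc1c(OCc2ccccc2)cc(OCc2ccccc2)cc1OCc1ccccc1
A1 | alternative 1 | 5,7-bis(benzyloxy)-8-[(7-methoxy-2-oxo-2H-chromen-8-yl)oxy]-2H-chromen-2-one (identical with 17) | COc1ccc2ccc(=O)oc2c1Oc1c(OCc3ccccc3)cc(OCc3ccccc3)c3ccc(=O)oc13
A2 | alternative 1 | 2-[2,4-bis(benzyloxy)-6-(propioloyloxy)phenoxy]-3-methoxyphenyl propiolate | COc1cccc(OC(=O)C#C)c1Oc1c(OCc2ccccc2)cc(OCc2ccccc2)cc1OC(=O)C#C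
A3 | alternative 2 | 8-[2-(dimethoxymethyl)-6-methoxyphenoxy]-5,7-dihydroxy-2,2-dimethyl-4H-1,3-benzodioxin-4-one | CC1(C)OC(=O)c2c(O)cc(O)c(Oc3c(OC)cccc3C(OC)OC)c2O1
A4 | alternative 2 | methyl 4-[2-(dimethoxymethyl)-6-methoxyphenoxy]-4-(2,2-dimethyl-4-oxo-4H-1,3-dioxin-6-yl)-3-oxobutanoate (racemate) | COC(=O)CC(=O)C(Oc1c(OC)cccc1C(OC)OC)C1=CC(=O)OC(C)(C)O1
A5 | alternative 3 | 8-{[5,7-bis(methoxymethoxy)-2-oxo-2H-chromen-8-yl]oxy}-7-methoxy-2H-chromen-2-one | COCOc1cc(OCOC)c2ccc(=O)oc2c1Oc1c(OC)ccc2ccc(=O)oc12
A6 | alternative 3 | (2E)-3-{2,4-bis(methoxymethoxy)-5-[(7-methoxy-2-oxo-2H-chromen-8-yl)oxy]phenyl}prop-2-enoic acid | OC(=O)/C=C/c1cc(Oc2c(OC)ccc3ccc(=O)oc23)c(OCOC)cc1OCOC
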